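## Retrosynthetic overview

1. The target ⇒ aminobicycle 22 + (E)-dec-2-enoic acid (amide bond made last).
2. Ring B (C1–C8–C7–C6–C5–C9) ⇒ intramolecular aldol (C5–C6) of spiro keto-lactol 20; this ring is formed last.
3. C7 ⇒ Rh–DuPhos hydrogenation of a (Z)-dehydroamino ester, made by HWE olefination of the C8 aldehyde (C8 is the former carboxyl carbon).
4. Ring-A oxygens ⇒ OH-directed epoxidation (C4–C5), C9 oxidation and SmI2 epoxide opening (gives C4-OH), second OH-directed epoxidation (C2–C3).
5. Ring A with the C1 carbinol ⇒ benzoic acid by enzymatic ipso,ortho-cis-dihydroxylation. Ring order: carbocycle A (from the arene) → oxirane → carbocycle B.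

Convention: isariotin numbering is used for every intermediate (C1 = hydroxylated bridgehead, C2/C3 = epoxide carbons, C4 = CHOH, C5 = CH bridgehead, C6 = CHOH, C7 = CHN, C8 = CH2, C9 = C=O). "β" is the face of the C1/C2/C3/C4/C5/C9 ring that carries C1-OH; C8 is α.

The stereochemical outcomes of Steps 2, 11, 12 and 18 are predictions from mechanism and precedent on close analogues; nothing here has been run.

## Route

**Step 1**
Reactants: 1, benzoic acid
Product: 2, (1S,2R)-1,2-dihydroxycyclohexa-3,5-diene-1-carboxylic acid (cis-diol; C1 and C9 of the target)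
Conditions: whole cells expressing benzoate 1,2-dioxygenase (Cupriavidus necator/Ralstonia eutropha B9, diol-dehydrogenase-deficient), sodium benzoate fed-batch, fructose, air, pH 7, 30 °C
Reagents that add atoms: dioxygen, O=O
Why: Enzymatic arene cis-dihydroxylation by a Rieske non-haem iron benzoate 1,2-dioxygenase adds O2 across the ipso/ortho carbons of the achiral arene, setting the C1 quaternary carbinol (and C9) in high ee.

**Step 2**
Reactants: 2
Product: 3, (1S,2R,3S,4R)-3,4-epoxy-1,2-dihydroxycyclohex-5-ene-1-carboxylic acid (4β,5β-epoxide in isariotin numbering, cis to both OH groups)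
Conditions: mCPBA, EtOAc, 23 °C
Reagents that add atoms: mCPBA, O=C(OO)c1cccc(Cl)c1
Why: Henbest (hydroxyl-directed Prilezhaev) epoxidation: the secondary allylic C9-OH delivers the peracid syn to the more electron-rich alkene, the one remote from the CO2H-bearing carbon, placing the future C4 oxygen on the β face.

**Step 3**
Reactants: 3
Product: 4, methyl ester of 3
Conditions: TMSCHN2, MeOH/PhMe, 0 °C → rt
Reagents that add atoms: (trimethylsilyl)diazomethane, C[Si](C)(C)C=[N+]=[N-]
Why: Diazoalkane esterification is neutral and leaves the vinyl epoxide and free diol untouched.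

**Step 4**
Reactants: 4
Product: 5, methyl ester with C1-OTMS and C9-OTMS (4β,5β-epoxide, Δ2,3)
Conditions: N-(trimethylsilyl)imidazole (3 equiv), CH2Cl2, rt
Reagents that add atoms: TMS-imidazole, C[Si](C)(C)n1ccnc1
Why: Silylation with a non-Lewis-acidic silyl donor masks both hydroxyls without activating the vinyl epoxide toward SN2′ (vinylogous Payne) migration, which silyl triflates would risk.

**Step 5**
Reactants: 5
Product: 6, C8 aldehyde (1,9-bis-OTMS, 4β,5β-epoxide, Δ2,3)
Conditions: DIBAL-H (1.2 equiv), CH2Cl2, −78 °C; Rochelle salt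
Reagents that add atoms: none
Why: DIBAL partial reduction of an α-silyloxy ester stops at the chelated tetrahedral intermediate, and the quaternary α-carbon means the aldehyde cannot epimerise or enolise.

**Step 6**
Reactants: 7, trimethyl phosphonoacetate
Product: 8, methyl 2-diazo-2-(dimethoxyphosphoryl)acetate
Conditions: NaH, THF, 0 °C; then p-ABSA, 0 °C → rt
Reagents that add atoms: 4-acetamidobenzenesulfonyl azide, CC(=O)Nc1ccc(cc1)S(=O)(=O)N=[N+]=[N-]
Why: Regitz diazo transfer onto the stabilised phosphonoacetate anion.

**Step 7**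
Reactants: 8; 9, benzyl carbamate
Product: 10, (±)-methyl 2-(benzyloxycarbonylamino)-2-(dimethoxyphosphoryl)acetate (racemic; its only stereocentre becomes sp2 in Step 8)
Conditions: Rh2(OAc)4 (1 mol%), PhMe, 80 °C
Reagents that add atoms: none (both reactants listed)
Why: Rh(II)-carbenoid N–H insertion into the carbamate gives the N-Cbz phosphonoglycinate directly.

**Step 8**
Reactants: 6; 10
Product: 11, methyl (Z)-2-(Cbz-amino)-3-[ring A]acrylate (ring A = 1,9-bis-OTMS, 4β,5β-epoxide, Δ2,3; new C8=C7 bond)
Conditions: DBU, CH2Cl2, 0 °C → rt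
Reagents that add atoms: none (both reactants listed)
Why: Horner–Wadsworth–Emmons olefination with an N-acyl phosphonoglycinate is reliably Z-selective and mild enough for the vinyl epoxide and TMS ethers.

**Step 9**
Reactants: 11
Product: 12, C1,C9-diol (Z-dehydroamino ester, 4β,5β-epoxide, Δ2,3)
Conditions: TBAF/AcOH (1:1), THF, 0 °C
Reagents that add atoms: none
Why: Buffered fluoride desilylation removes both TMS ethers without generating a free alkoxide next to the vinyl epoxide.

**Step 10**
Reactants: 12
Product: 13, C9 ketone (α,β-epoxy ketone; C1-OH free)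
Conditions: (COCl)2, DMSO, CH2Cl2, −78 °C; Et3N, −78 → −20 °C
Reagents that add atoms: none
Why: Swern oxidation converts the secondary C9-OH of the sec/tert 1,2-diol to the ketone without glycol cleavage, and the tertiary C1-OH cannot be oxidised.

**Step 11**
Reactants: 13
Product: 14, β-hydroxy ketone: C9=O, C5H2, C4β-OH, Δ2,3, C1-OH
Conditions: SmI2 (2.2 equiv), THF/MeOH, −90 °C; pH 7 buffer
Reagents that add atoms: none
Why: SmI2 reductive cleavage of the α,β-epoxy ketone breaks only the Cα–O (C5–O) bond via the ketyl, so C4 keeps its β oxygen with retention and C5 becomes the enolisable CH2; at −90 °C this is much faster than reduction of the enamide ester or loss of the tertiary α′-OH.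

**Step 12**
Reactants: 14
Product: 15, 2β,3β-epoxide (C1β-OH, C4β-OH, C9=O)
Conditions: mCPBA, NaHCO3, CH2Cl2, 0 °C
Reagents that add atoms: mCPBA, O=C(OO)c1cccc(Cl)c1
Why: Henbest-directed epoxidation: both flanking allylic hydroxyls (C1-OH, C4-OH) lie on the β face and the C1 side chain blocks the α face, so the oxirane forms all-cis, and the electron-poor enamide and the ketone (Baeyer–Villiger) react far more slowly.

**Step 13**
Reactants: 15
Product: 16, C4-OTES ether
Conditions: TESCl, imidazole, DMF, 0 °C
Reagents that add atoms: chlorotriethylsilane, CC[Si](Cl)(CC)CC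
Why: Selective silylation of the only secondary hydroxyl (the tertiary C1-OH is inert) protects C4-OH from the later oxidation.

**Step 14**
Reactants: 16
Product: 17, methyl (S)-2-(Cbz-amino)-3-[ring A]propanoate (C7 = S); may partly close to the spiro-γ-lactone with C1-OH, which converges in Step 15
Conditions: [Rh(cod)((S,S)-Et-DuPhos)]OTf (2 mol%), H2 (5 atm), MeOH, rt
Reagents that add atoms: none (H2 only)
Why: Rh–DuPhos asymmetric hydrogenation of the chelating Z-enamide sets C7 (S, L-amino-acid sense) under catalyst control, and no other C=C remains in the molecule.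

**Step 15**
Reactants: 17
Product: 18, triol: C6 primary OH, C9 secondary OH (epimer mixture, inconsequential), C1-OH; C4-OTES, epoxide and NHCbz intact
Conditions: LiBH4, THF/MeOH, 0 °C
Reagents that add atoms: none
Why: Borohydride reduction takes the ester (or lactone) to the C6 alcohol and unavoidably reduces the C9 ketone, while carbamate, silyl ether and the hindered epoxide survive.

**Step 16**
Reactants: 18
Product: 19, spiro keto-lactol: C9=O; C6 aldehyde closed onto C1-OH as a five-membered lactol (anomer mixture); C4-OTES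
Conditions: (COCl)2, DMSO, CH2Cl2, −78 °C; i-Pr2NEt, −78 → −30 °C
Reagents that add atoms: none
Why: A double Swern oxidation restores the C9 ketone and forms the C6 aldehyde in one operation; the aldehyde is trapped as the lactol only after the oxidant is spent, which also shields C7 from epimerisation.

**Step 17**
Reactants: 19
Product: 20, spiro keto-lactol with free C4β-OH
Conditions: HF·pyridine, pyridine, THF, 0 °C
Reagents that add atoms: none
Why: Buffered fluoride desilylation frees C4-OH so that the following enolate has no β-leaving group (avoids E1cB loss of a silyloxy group).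

**Step 18**
Reactants: 20
Product: 21, N-Cbz bicycle: benzyl N-[1,4,6-trihydroxy-2,3-epoxy-9-oxobicyclo[3.3.1]nonan-7-yl]carbamate with the target configuration at C1–C7
Conditions: K2CO3 (0.5 equiv), MeOH, 0 °C → rt; pH 7 buffer quench
Reagents that add atoms: none
Why: Intramolecular aldol addition: only C5 can enolise (C1 is quaternary), the three-atom tether forces the new C5–C6 bond cis to C8, and the chair transition state with NHCbz equatorial and the aldehyde oxygen held toward the C9 oxygen gives axial C6-OH (hydrogen-bonded to C9=O); the bridgehead product can no longer enolise or dehydrate.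

**Step 19**
Reactants: 21
Product: 22, free C7 amine
Conditions: H2 (1 atm), 10% Pd/C, EtOAc/MeOH, rt
Reagents that add atoms: none
Why: Cbz hydrogenolysis is neutral, and the aliphatic epoxide and hindered bridging ketone are not reduced.

**Step 20**
Reactants: 22; 23, (E)-dec-2-enoic acid
Product: 24, target
Conditions: EDC·HCl, HOBt, N-methylmorpholine, DMF, 0 °C → rt
Reagents that add atoms: none (both reactants listed)
Why: Carbodiimide/HOBt amide coupling acylates the amine chemoselectively over the three hydroxyls under near-neutral conditions that spare the β-hydroxy ketone and epoxide.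

## Compound list

1 | benzoic acid | OC(=O)c1ccccc1 | starting material
2 | (1S,2R)-1,2-dihydroxycyclohexa-3,5-diene-1-carboxylic acid | OC(=O)[C@]1(O)C=CC=C[C@H]1O | intermediate
3 | (1S,2R,3S,4R)-3,4-epoxy-1,2-dihydroxycyclohex-5-ene-1-carboxylic acid | OC(=O)[C@]1(O)C=C[C@H]2O[C@H]2[C@H]1O | intermediate
4 | methyl ester of 3 | COC(=O)[C@]1(O)C=C[C@H]2O[C@H]2[C@H]1O | intermediate
5 | 1,9-bis-O-TMS ether of 4 | COC(=O)[C@]1(O[Si](C)(C)C)C=C[C@H]2O[C@H]2[C@H]1O[Si](C)(C)C | intermediate
6 | C8 aldehyde (bis-TMS, 4β,5β-epoxide, Δ2,3) | O=C[C@]1(O[Si](C)(C)C)C=C[C@H]2O[C@H]2[C@H]1O[Si](C)(C)C | intermediate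
7 | trimethyl phosphonoacetate | COC(=O)CP(=O)(OC)OC | starting material
8 | methyl 2-diazo-2-(dimethoxyphosphoryl)acetate | COC(=O)C(=[N+]=[N-])P(=O)(OC)OC | intermediate
9 | benzyl carbamate | NC(=O)OCc1ccccc1 | starting material
10 | (±)-methyl 2-(Cbz-amino)-2-(dimethoxyphosphoryl)acetate | COC(=O)C(NC(=O)OCc1ccccc1)P(=O)(OC)OC | intermediate
11 | (Z)-dehydroamino ester, bis-TMS | COC(=O)/C(NC(=O)OCc1ccccc1)=C/[C@]1(O[Si](C)(C)C)C=C[C@H]2O[C@H]2[C@H]1O[Si](C)(C)C | intermediate
12 | (Z)-dehydroamino ester, C1,C9-diol | COC(=O)/C(NC(=O)OCc1ccccc1)=C/[C@]1(O)C=C[C@H]2O[C@H]2[C@H]1O | intermediate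
13 | C9 ketone, 4β,5β-epoxide | COC(=O)/C(NC(=O)OCc1ccccc1)=C/[C@]1(O)C=C[C@H]2O[C@H]2C1=O | intermediate
14 | C9 ketone, C4β-OH, Δ2,3 | COC(=O)/C(NC(=O)OCc1ccccc1)=C/[C@]1(O)C=C[C@@H](O)CC1=O | intermediate
15 | C9 ketone, C4β-OH, 2β,3β-epoxide | COC(=O)/C(NC(=O)OCc1ccccc1)=C/[C@]1(O)[C@H]2O[C@H]2[C@@H](O)CC1=O | intermediate
16 | C4-OTES ether of 15 | COC(=O)/C(NC(=O)OCc1ccccc1)=C/[C@]1(O)[C@H]2O[C@H]2[C@@H](O[Si](CC)(CC)CC)CC1=O | intermediate
17 | (S)-N-Cbz amino ester (C7 = S) | COC(=O)[C@@H](NC(=O)OCc1ccccc1)C[C@]1(O)[C@H]2O[C@H]2[C@@H](O[Si](CC)(CC)CC)CC1=O | intermediate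
18 | C6/C9/C1 triol (C9 epimers) | OC[C@@H](NC(=O)OCc1ccccc1)C[C@]1(O)[C@H]2O[C@H]2[C@@H](O[Si](CC)(CC)CC)CC1O | intermediate
19 | spiro keto-lactol, C4-OTES (anomers) | OC1O[C@@]2(C[C@@H]1NC(=O)OCc1ccccc1)[C@H]3O[C@H]3[C@@H](O[Si](CC)(CC)CC)CC2=O | intermediate
20 | spiro keto-lactol, C4-OH (anomers) | OC1O[C@@]2(C[C@@H]1NC(=O)OCc1ccccc1)[C@H]3O[C@H]3[C@@H](O)CC2=O | intermediate
21 | N-Cbz aminobicycle | O=C(OCc1ccccc1)N[C@H]1C[C@@]2(O)C(=O)[C@H]([C@H](O)[C@@H]3O[C@@H]32)[C@H]1O | intermediate
22 | free aminobicycle | N[C@H]1C[C@@]2(O)C(=O)[C@H]([C@H](O)[C@@H]3O[C@@H]32)[C@H]1O | intermediate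
23 | (E)-dec-2-enoic acid | CCCCCCC/C=C/C(=O)O | starting material
24 | target | CCCCCCC/C=C/C(=O)N[C@H]1C[C@@]2(O)C(=O)[C@H]([C@H](O)[C@@H]3O[C@@H]32)[C@H]1O | target

## Summary

Total steps: 20 (18 on the main line plus 2 to prepare olefination reagent 10).
Longest linear sequence: 18 steps (benzoic acid → target; Steps 1–5 and 8–20).

Steps most likely to fail, with fallbacks:

1. **Step 18 (base-mediated aldol).** Risks are wrong C6 epimer, retro-aldol or elimination. Fallback: generate the C5 enolate reductively instead of by deprotonation. Omit Step 11, install the 2β,3β-epoxide on 12 with VO(acac)2/TBHP directed by C1-OH, and carry the 4β,5β-epoxide to the keto-lactol stage (no C4 protection needed). Then close ring B with SmI2 (THF, −78 °C): epoxide C–O cleavage gives the C5 samarium enolate regiospecifically, which adds to the aldehyde through a chelated transition state and delivers C4-OH and C6-OH together.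

2. **Step 14 (asymmetric hydrogenation of a hindered, polyfunctional enamide).** Fallback: drop the amino-acid side chain. Olefinate 6 with Ph3P=CHCO2Me, conjugate-reduce, and carry a plain C8–C7–C6 chain through the same ring-A chemistry and aldol. Then introduce nitrogen after bicyclisation by Rh2(esp)2/PhI(OAc)2 C–H amination of a C6-O-carbamate. The tether can only reach the exo C7–H cis to C6-O, and the resulting oxazolidinone is opened and acylated.

3. **Step 11 (SmI2 opening next to a tertiary α′-OH and an enamide ester).** Fallback: change the order so the reduction is run on a substrate with no reducible side chain. Reduce 4 to the C8 carbinol (NaBH4), protect it as the TBDPS ether, and carry out C9 oxidation, epoxy-ketone opening (two-electron selenoborate Na[PhSeB(OEt)3] rather than single-electron transfer) and directed epoxidation. Only then unveil and oxidise C8 and build the dehydroamino ester.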